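(The readings were generated by integration from invented constants; the scatter is artificial.)

If we want to know how much mono adduct stands at a late time, we first need to know how long it lives once formed. Starting material and coupling partner give the mono adduct, and in both earlier runs the adduct rises and then falls.

| flask | starting material | coupling partner | remark | time |
|---|---|---|---|---|
| grey | 1 mM | 0.88 mM | run made earlier |  |
| green | 1 mM | 2.8 mM | run made earlier |  |
| epsilon | 1.0 mM | 0.600 mM |  | 3.0 min |
| gamma | 1.0 mM | 1.20 mM |  | 3.0 min |
| theta | 1.0 mM | 2.50 mM |  | 3.0 min |

- grey (time / s: mono adduct / %): 10.0: 15.6; 12.0: 17.0; 15.0: 17.5; 25.0: 19.0; 40.0: 17.5; 60.0: 14.7; 90.0: 13.0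
- green (time / s: mono adduct / %): 10.0: 32.1; 12.0: 32.3; 15.0: 31.9; 25.0: 27.6; 40.0: 19.4; 60.0: 10.7; 90.0: 5.3

(standard deviation of a reading: 0.5 percentage points)

- the earlier runs were read with a standard deviation of 0.5 percentage points
- "hardly changes" means that all values lie within two and a half points (for a concentration: within two and a half percent of the largest)

1. amount of mono adduct at the end, in percent of the starting material charged for epsilon, gamma, theta, in this order
2. the shape of the row from first to last (rises, then falls / hardly changes / falls, then rises / rises all the way / falls all the way)

The green run holds 2.80 parts of partner per part of starting material, and its adduct falls from 19.4% at 40.0 s to 5.3% at 90.0 s. This gives 0.445 min as the tail half-life, the time in which late adduct halves in green with partner in excess, a pseudo-first-order reading.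

We carry this to theta by running green's last reading on to 3.0 min, which gives our own estimate of 0.513%. Theta holds 2.50 parts of partner, less than green, so we take our figure as a low estimate for theta.

The forecast gives 9.5%, 12% and 1.5%, a row that rises, then falls, and its theta value is higher than ours. For epsilon it reasons that “the partner runs out sooner and less adduct forms”.

The flask gives 4.33%, 10.4% and 1.40%, a row that rises, then falls. The forecast and the flask part most plainly at epsilon.

    coupling partner + mono adduct → double product (k = 19.7 M⁻¹ s⁻¹)
    starting material + coupling partner → mono adduct (k = 33.2 M⁻¹ s⁻¹)
    starting material + coupling partner → other mono adduct (k = 6.79 M⁻¹ s⁻¹)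
    coupling partner + other mono adduct → double product (k = 15.2 M⁻¹ s⁻¹)
    starting material + mono adduct → side product (k = 57.7 M⁻¹ s⁻¹)

In epsilon the mono adduct also reacts with starting material to give side product, and at 0.281 min its half-life by this step is 0.29 min, shorter than green's tail half-life of 0.445 min and short against 3.0 min. At the end of epsilon, with 16.3% of the starting material and 5.27% of the partner left, the adduct is made at 0.395 of the rate at which it is used, each step taken net, and it stands at 4.33%.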